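The noon flask was the one I had to act on at 5.0 h, and the decision was what to change then.

common to all: starting material 2.2 M
- noon: reagent 1.1 M; the very flask that is asked about, followed so far
- dusk: reagent 1.7 M; run made earlier
- flask: reagent 1.10 M; time 5.0 h

noon run (percent of the starting material charged)

| time / h | target / % | starting material / % |
|---|---|---|
| 0.500 | 13.9 | 62.9 |
| 1.00 | 22.3 | 62.2 |
| 1.50 | 25.4 | 60.0 |
| 2.00 | 27.7 | 60.4 |
| 2.50 | 28.7 | 60.0 |
| 3.00 | 28.7 | 59.4 |

dusk run (percent of the starting material charged)

| time / min | target / % | starting material / % |
|---|---|---|
| 1.50 | 1.6 | 47.2 |
| 5.00 | 4.0 | 46.2 |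
| 8.00 | 6.7 | 46.4 |
| 12.0 | 9.8 | 46.3 |
| 20.0 | 14.4 | 46.1 |
| 25.0 | 18.4 | 45.7 |

(readings scatter by 0.5 percentage points)

- gamma: at 5.0 h add reagent, 50.0 % of the amount charged, then wait 1.5 h
- theta: at 5.0 h take out 90 % of the target then present, then wait 1.5 h
- alpha: change nothing and wait 1.5 h more

1. target, in percent of the starting material first charged, at 5.0 h
2. what to do for the largest gain in target; "none" if nothing gains more than 2 percentage points (gamma / theta / alpha / none)
3. target present, with what was taken out counted in, in percent of the starting material first charged, after gamma
4. target present, with what was taken out counted in, in percent of the starting material first charged, after theta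

- what is taken out of target is counted as made
- additions bring no volume worth counting

In noon, target read 28.7 % at 2.50 h and 28.7 % at 3.00 h, flat within the scatter of 0.5 percentage points, while 59.4 % of the starting material stood unused. Reagent was the limiting reagent by my reading, its charge half that of starting material. Dusk, with more reagent, showed less starting material at its first reading, 47.2 % against 62.9 % in noon. So I watched c(reagent) and reckoned 0.574: the yield on reagent, moles of target at the stall per mole of reagent charged. I expected noon to stand near 28.7 % at 5.0 h. Gamma adds 0.550 M of reagent, which at that yield is worth 14 points, giving 43.0 %. This yield gave me no figure for theta.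

The forecast said 29 %, 40 % after gamma and 38 % after theta, and chose gamma, on the ground that "Adding reagent pulls more complex from the large free pool of starting material". Its gamma figure stood lower than mine.

The flask gave 28.4 %, then 40.1 % after gamma and 34.0 % after theta, and the best choice was gamma. Gamma's gain came to 0.467 moles of target per mole of reagent added, against the 0.574 I had carried.

    reagent ⇌ dormant form (K = 8.60, k = 0.0150 min⁻¹)
    target ⇌ isomer of the product (K = 0.510, k = 0.00380 min⁻¹)
    adduct → target (k = 0.0180 min⁻¹)
    starting material + reagent ⇌ adduct (K = 2.10 M⁻¹, k = 3.50 M⁻¹ min⁻¹)

At 0.00146 h, adduct made target with a half-life of 0.64 h, shorter than the 0.77 h of reagent's forward loss to dormant form alone. At 5.00 h the flask held free reagent at 0.617 % of its own charge, adduct at 0.826 % of the starting material charged, and dormant form at 0.177 M.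

In the neighbouring flask with 0.28 M of reagent, the yield on reagent gives 7.31 % of target. The computed flask gave 7.65 %.

The readings come from a simulation with made-up constants; scatter was added.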